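**Plan**

1. The chain is numbered C1 (ester carbon) to C5 (benzylic CH2), and the target is the (2R,3S) isomer. The C4 ketone is γ to the C1 carboxyl and C5 carries the prenylated aryl ring, so C4=O and C5–aryl are traced to a C4≡C5 alkyne: the C1 carboxylate adds to C4 (five-membered ring O–C1–C2–C3–C4) while the aryl group is placed on C5.
2. Cuts, in retrosynthetic order: three O–Si bonds; C1–OMe (the ester comes from methanolysis of an enol lactone, which restores the O–C4 bond); O–C4 together with C5–aryl (alkynoic acid plus aryl iodide); C3–C4 (alkynyl onto the benzylic carbon of a cis-epoxy alcohol); the aryl–carbon bonds of both halves, back to 4-iodophenol.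
3. Forward: 4-iodophenol is ortho-prenylated and silylated to the aryl iodide (steps 1–2). Its pivalate is taken through Sonogashira coupling, Lindlar reduction, epoxidation, alkynylalane opening, protecting-group exchange and oxidation to the pent-4-ynoic acid (steps 3–11).
4. Step 12 joins the two halves and closes the only ring of the route, the enol lactone. Methanol opens it again to the methyl ester and the C4 ketone (step 13), and fluoride removes the silyl groups (step 14).
5. Stereochemistry: C2 and C3 are both set by Sharpless epoxidation of a Z-allylic alcohol with L-(+)-tartrate (2S,3R cis-epoxide), followed by inversion at C3 when the alkynyl group is delivered. No later step breaks a bond at C2 or C3.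

Key step: step 12

Remark on configuration: an E-allylic alcohol (trans-epoxide) would give the C3 epimer of the target after inverting opening at C3, so the Z-alkene is used. The C3 descriptor switches between R and S as the alkyne substituent changes (CIP priorities only; the geometry is unchanged).

Remark on protection: the para oxygen is carried as a pivalate through steps 3–7 so that the benzylic epoxide is not prone to ionise and opens with clean inversion. It is exchanged for a silyl ether afterwards.

**Route**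

Step 1
Reactants: 1 4-iodophenol; 2 prenyl bromide (1-bromo-3-methylbut-2-ene)
Product: 4 4-iodo-2-(3-methylbut-2-en-1-yl)phenol, via sodium 4-iodophenoxide 3 (not isolated)
Conditions: NaH, toluene, 0 °C to rt; then 2, rt
Reagents that add atoms: none
Why: Ortho-C-alkylation of a phenoxide: in a non-polar solvent the tight sodium phenoxide ion pair should react with the allylic bromide through carbon, and with the para position blocked by iodine only the ortho position is open (the O-prenyl ether is the expected by-product).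

Step 2
Reactants: 4 4-iodo-2-(3-methylbut-2-en-1-yl)phenol
Product: 5 [4-iodo-2-(3-methylbut-2-en-1-yl)phenoxy]triisopropylsilane
Conditions: TIPSCl, imidazole, DMF, rt
Reagents that add atoms: triisopropylsilyl chloride, CC(C)[Si](Cl)(C(C)C)C(C)C
Why: Standard O-silylation of a phenol; the hindered silyl ether should withstand Et3N/DMSO and cold methoxide and leave with fluoride at the end.

Step 3
Reactants: 1 4-iodophenol
Product: 6 4-iodophenyl pivalate
Conditions: PivCl, Et3N, DMAP (cat.), CH2Cl2, 0 °C to rt
Reagents that add atoms: pivaloyl chloride, CC(C)(C)C(Cl)=O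
Why: DMAP-catalysed acylation; the pivalate turns the para oxygen into a weak donor so that the later benzylic epoxide reacts by an SN2 course, and it is hindered enough to resist the alane of step 7.

Step 4
Reactants: 6 4-iodophenyl pivalate; 7 propargyl alcohol
Product: 8 4-(3-hydroxyprop-1-yn-1-yl)phenyl pivalate
Conditions: PdCl2(PPh3)2 (2 mol%), CuI (4 mol%), Et3N, THF, rt
Reagents that add atoms: none
Why: Sonogashira coupling of an aryl iodide with a terminal alkyne at room temperature, which tolerates the aryl ester and the free alcohol.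

Step 5
Reactants: 8 4-(3-hydroxyprop-1-yn-1-yl)phenyl pivalate
Product: 9 4-[(Z)-3-hydroxyprop-1-en-1-yl]phenyl pivalate
Conditions: H2 (1 atm), Pd/CaCO3 poisoned with Pb(OAc)2 (Lindlar catalyst), quinoline, EtOAc, rt
Reagents that add atoms: none
Why: Lindlar semihydrogenation adds H2 syn on the poisoned surface and should give the Z-alkene; quinoline and monitoring of hydrogen uptake limit over-reduction.

Step 6
Reactants: 9 4-[(Z)-3-hydroxyprop-1-en-1-yl]phenyl pivalate
Product: 10 (2S,3R)-2,3-epoxy-3-[4-(pivaloyloxy)phenyl]propan-1-ol (cis-epoxy alcohol)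
Conditions: Ti(OiPr)4 (20 mol%), L-(+)-diisopropyl tartrate (24 mol%), t-BuOOH, 4 Å molecular sieves, CH2Cl2, −20 °C
Reagents that add atoms: tert-butyl hydroperoxide, CC(C)(C)OO
Why: Sharpless asymmetric epoxidation: with L-(+)-tartrate the titanium-bound peroxide is delivered to the face that gives 2S at the carbon next to CH2OH, and syn oxygen transfer to the Z-alkene then fixes 3R; Z substrates are known to react more slowly and less selectively than E ones, so enantiomeric purity is to be assayed at this stage.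

Step 7
Reactants: 10 (2S,3R)-2,3-epoxy-3-[4-(pivaloyloxy)phenyl]propan-1-ol; 11 trimethylsilylacetylene
Product: 14 (2R,3R)-3-[4-(pivaloyloxy)phenyl]-5-(trimethylsilyl)pent-4-yne-1,2-diol, via lithium (trimethylsilyl)acetylide 12 (not isolated), via diethyl[(trimethylsilyl)ethynyl]alane 13 (not isolated)
Conditions: 11, n-BuLi, toluene, 0 °C; Et2AlCl, 0 °C to rt; then 10, 0 °C to rt; aq. potassium sodium tartrate work-up
Reagents that add atoms: none
Why: Alkoxide-directed opening of a 2,3-epoxy alcohol by a diethylalkynylalane: the aluminium alkoxide anchors the reagent, the alkynyl group should attack the benzylic C3 with inversion (SN2) while C2 keeps its oxygen, so the cis-epoxide gives the C2/C3 relationship of the target.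

Step 8
Reactants: 14 (2R,3R)-3-[4-(pivaloyloxy)phenyl]-5-(trimethylsilyl)pent-4-yne-1,2-diol
Product: 15 (2R,3S)-3-(4-hydroxyphenyl)pent-4-yne-1,2-diol
Conditions: K2CO3, MeOH, rt; aq. NH4Cl
Reagents that add atoms: none
Why: Carbonate-promoted methanolysis should cleave the aryl pivalate (transesterification) and the alkynyl C–Si bond (protodesilylation) in one operation without touching either stereocentre.

Step 9
Reactants: 15 (2R,3S)-3-(4-hydroxyphenyl)pent-4-yne-1,2-diol
Product: 16 (2R,3S)-1,2-bis[(tert-butyldimethylsilyl)oxy]-3-{4-[(tert-butyldimethylsilyl)oxy]phenyl}pent-4-yne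
Conditions: TBSOTf, 2,6-lutidine, CH2Cl2, −78 to 0 °C
Reagents that add atoms: tert-butyldimethylsilyl triflate, CC(C)(C)[Si](C)(C)OS(=O)(=O)C(F)(F)F
Why: Exhaustive silylation with a silyl triflate and a hindered pyridine base covers the phenol, the primary and the hindered secondary hydroxyl at once; the C2 silyl ether later keeps that oxygen from competing for the activated alkyne in step 12.

Step 10
Reactants: 16 (2R,3S)-1,2-bis[(tert-butyldimethylsilyl)oxy]-3-{4-[(tert-butyldimethylsilyl)oxy]phenyl}pent-4-yne
Product: 17 (2R,3S)-2-[(tert-butyldimethylsilyl)oxy]-3-{4-[(tert-butyldimethylsilyl)oxy]phenyl}pent-4-yn-1-ol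
Conditions: CSA (10 mol%), MeOH–CH2Cl2 (1:1), 0 °C
Reagents that add atoms: none
Why: Acid-catalysed methanolysis of silyl ethers is fastest at the least hindered primary position, while aryl and secondary silyl ethers react slowly under these conditions.

Step 11
Reactants: 17 (2R,3S)-2-[(tert-butyldimethylsilyl)oxy]-3-{4-[(tert-butyldimethylsilyl)oxy]phenyl}pent-4-yn-1-ol
Product: 19 (2R,3S)-2-[(tert-butyldimethylsilyl)oxy]-3-{4-[(tert-butyldimethylsilyl)oxy]phenyl}pent-4-ynoic acid, via silyloxy aldehyde 18 (not isolated)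
Conditions: TEMPO (20 mol%), PhI(OAc)2 (2.5 equiv), MeCN–H2O (1:1), rt
Reagents that add atoms: water, O
Why: Oxoammonium (TEMPO/PhI(OAc)2) oxidation in aqueous acetonitrile takes the primary alcohol through the aldehyde hydrate to the acid under near-neutral conditions, so the α-silyloxy centre should not epimerise and the alkyne and aryl silyl ether should survive.

Step 12
Reactants: 19 (2R,3S)-2-[(tert-butyldimethylsilyl)oxy]-3-{4-[(tert-butyldimethylsilyl)oxy]phenyl}pent-4-ynoic acid; 5 [4-iodo-2-(3-methylbut-2-en-1-yl)phenoxy]triisopropylsilane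
Product: 20 (3R,4S,5E)-3-[(tert-butyldimethylsilyl)oxy]-4-{4-[(tert-butyldimethylsilyl)oxy]phenyl}-5-{[3-(3-methylbut-2-en-1-yl)-4-(triisopropylsilyloxy)phenyl]methylidene}oxolan-2-one
Conditions: Pd(OAc)2(PPh3)2 (5 mol%), Et3N, n-Bu4NCl, DMSO, rt to 40 °C
Reagents that add atoms: none
Why: Oxidative addition of aryl iodide 5 to zerovalent palladium gives an arylpalladium iodide that π-binds the terminal alkyne of the triethylammonium carboxylate of 19; the carboxylate oxygen attacks C4 anti to palladium and reductive elimination from the resulting vinyl(aryl)palladium forms the C5–aryl bond. The closest known reaction type is the palladium-catalysed cyclisation–coupling of pent-4-ynoic acids with aryl halides to (E)-5-arylidene butyrolactones. The one ring formed (O–C1–C2–C3–C4) closes 5-exo-dig, which the three-atom tether between carboxylate and alkyne strongly favours over 6-endo attack at C5. No stereocentre is created: C2 and C3 are spectators that Et3N cannot deprotonate, and the E geometry follows from anti oxypalladation and retentive reductive elimination. The step needs O-attack at C4 and arylation at C5 instead of alkynyl C–H coupling or protonolysis, and the absence of copper, the internal carboxylate nucleophile and the unhindered alkyne terminus should secure this. A Z isomer would also converge, because step 13 erases the alkene geometry.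

Step 13
Reactants: 20 (3R,4S,5E)-enol lactone
Product: 22 methyl (2R,3S)-2-[(tert-butyldimethylsilyl)oxy]-3-{4-[(tert-butyldimethylsilyl)oxy]phenyl}-5-[3-(3-methylbut-2-en-1-yl)-4-(triisopropylsilyloxy)phenyl]-4-oxopentanoate, via C4 enol 21 (not isolated)
Conditions: NaOMe (10 mol%), MeOH–THF, −40 °C; AcOH quench at −40 °C
Reagents that add atoms: methanol, CO
Why: Transesterification of an enol ester: methoxide adds to the activated lactone carbonyl and expels the C4 enol(ate), which is protonated at C5 to the ketone; acyl transfer should be much faster than removal of the hindered C3–H at −40 °C, and the acid quench removes the base before warming.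

Step 14
Reactants: 22 methyl (2R,3S)-2-[(tert-butyldimethylsilyl)oxy]-3-{4-[(tert-butyldimethylsilyl)oxy]phenyl}-5-[3-(3-methylbut-2-en-1-yl)-4-(triisopropylsilyloxy)phenyl]-4-oxopentanoate
Product: 23 methyl (2R,3S)-2-hydroxy-5-[4-hydroxy-3-(3-methylbut-2-en-1-yl)phenyl]-3-(4-hydroxyphenyl)-4-oxopentanoate
Conditions: Bu4NF, AcOH (1:1), THF, 0 °C to rt
Reagents that add atoms: none
Why: Fluoride-induced desilylation buffered with acetic acid should cleave both aryl silyl ethers and the α-silyloxy ester without exposing the β-hydroxy ketone to base, so retro-aldol cleavage, dehydration and C3 epimerisation are avoided.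

**Compound list**

1 | 4-iodophenol | Oc1ccc(I)cc1 | starting material
2 | prenyl bromide (1-bromo-3-methylbut-2-ene) | CC(C)=CCBr | starting material
3 | sodium 4-iodophenoxide | [Na+].[O-]c1ccc(I)cc1 | intermediate
4 | 4-iodo-2-(3-methylbut-2-en-1-yl)phenol | Oc1ccc(I)cc1CC=C(C)C | intermediate
5 | [4-iodo-2-(3-methylbut-2-en-1-yl)phenoxy]triisopropylsilane | Ic1ccc(O[Si](C(C)C)(C(C)C)C(C)C)c(CC=C(C)C)c1 | intermediate
6 | 4-iodophenyl pivalate | CC(C)(C)C(=O)Oc1ccc(I)cc1 | intermediate
7 | propargyl alcohol | OCC#C | starting material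
8 | 4-(3-hydroxyprop-1-yn-1-yl)phenyl pivalate | CC(C)(C)C(=O)Oc1ccc(C#CCO)cc1 | intermediate
9 | 4-[(Z)-3-hydroxyprop-1-en-1-yl]phenyl pivalate | CC(C)(C)C(=O)Oc1ccc(/C=C\CO)cc1 | intermediate
10 | (2S,3R)-2,3-epoxy-3-[4-(pivaloyloxy)phenyl]propan-1-ol (cis) | OC[C@@H]1O[C@@H]1c1ccc(OC(=O)C(C)(C)C)cc1 | intermediate
11 | trimethylsilylacetylene | C#C[Si](C)(C)C | starting material
12 | lithium (trimethylsilyl)acetylide | [Li]C#C[Si](C)(C)C | intermediate
13 | diethyl[(trimethylsilyl)ethynyl]alane | CC[Al](CC)C#C[Si](C)(C)C | intermediate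
14 | (2R,3R)-3-[4-(pivaloyloxy)phenyl]-5-(trimethylsilyl)pent-4-yne-1,2-diol | OC[C@H](O)[C@@H](C#C[Si](C)(C)C)c1ccc(OC(=O)C(C)(C)C)cc1 | intermediate
15 | (2R,3S)-3-(4-hydroxyphenyl)pent-4-yne-1,2-diol | OC[C@H](O)[C@@H](C#C)c1ccc(O)cc1 | intermediate
16 | (2R,3S)-1,2-bis[(tert-butyldimethylsilyl)oxy]-3-{4-[(tert-butyldimethylsilyl)oxy]phenyl}pent-4-yne | CC(C)(C)[Si](C)(C)OC[C@H](O[Si](C)(C)C(C)(C)C)[C@@H](C#C)c1ccc(O[Si](C)(C)C(C)(C)C)cc1 | intermediate
17 | (2R,3S)-2-[(tert-butyldimethylsilyl)oxy]-3-{4-[(tert-butyldimethylsilyl)oxy]phenyl}pent-4-yn-1-ol | OC[C@H](O[Si](C)(C)C(C)(C)C)[C@@H](C#C)c1ccc(O[Si](C)(C)C(C)(C)C)cc1 | intermediate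
18 | (2R,3S)-2-[(tert-butyldimethylsilyl)oxy]-3-{4-[(tert-butyldimethylsilyl)oxy]phenyl}pent-4-ynal | O=C[C@H](O[Si](C)(C)C(C)(C)C)[C@@H](C#C)c1ccc(O[Si](C)(C)C(C)(C)C)cc1 | intermediate
19 | (2R,3S)-2-[(tert-butyldimethylsilyl)oxy]-3-{4-[(tert-butyldimethylsilyl)oxy]phenyl}pent-4-ynoic acid | OC(=O)[C@H](O[Si](C)(C)C(C)(C)C)[C@@H](C#C)c1ccc(O[Si](C)(C)C(C)(C)C)cc1 | intermediate
20 | (3R,4S,5E)-3-[(tert-butyldimethylsilyl)oxy]-4-{4-[(tert-butyldimethylsilyl)oxy]phenyl}-5-{[3-(3-methylbut-2-en-1-yl)-4-(triisopropylsilyloxy)phenyl]methylidene}oxolan-2-one (3-silyloxy and 4-aryl cis) | O=C1O/C(=C/c2ccc(O[Si](C(C)C)(C(C)C)C(C)C)c(CC=C(C)C)c2)[C@@H](c2ccc(O[Si](C)(C)C(C)(C)C)cc2)[C@H]1O[Si](C)(C)C(C)(C)C | intermediate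
21 | methyl (2R,3S,4E)-2-[(tert-butyldimethylsilyl)oxy]-3-{4-[(tert-butyldimethylsilyl)oxy]phenyl}-4-hydroxy-5-[3-(3-methylbut-2-en-1-yl)-4-(triisopropylsilyloxy)phenyl]pent-4-enoate (C4 enol) | COC(=O)[C@H](O[Si](C)(C)C(C)(C)C)[C@@H](/C(O)=C\c1ccc(O[Si](C(C)C)(C(C)C)C(C)C)c(CC=C(C)C)c1)c1ccc(O[Si](C)(C)C(C)(C)C)cc1 | intermediate
22 | methyl (2R,3S)-2-[(tert-butyldimethylsilyl)oxy]-3-{4-[(tert-butyldimethylsilyl)oxy]phenyl}-5-[3-(3-methylbut-2-en-1-yl)-4-(triisopropylsilyloxy)phenyl]-4-oxopentanoate | COC(=O)[C@H](O[Si](C)(C)C(C)(C)C)[C@@H](C(=O)Cc1ccc(O[Si](C(C)C)(C(C)C)C(C)C)c(CC=C(C)C)c1)c1ccc(O[Si](C)(C)C(C)(C)C)cc1 | intermediate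
23 | methyl (2R,3S)-2-hydroxy-5-[4-hydroxy-3-(3-methylbut-2-en-1-yl)phenyl]-3-(4-hydroxyphenyl)-4-oxopentanoate | COC(=O)[C@H](O)[C@@H](C(=O)Cc1ccc(O)c(CC=C(C)C)c1)c1ccc(O)cc1 | target

**Step count and risks**

Total steps: 14. Longest linear sequence: 12 steps (steps 3–14, from 4-iodophenol).

Steps most likely to fail:

1. Step 12. What may go wrong: protonolysis of the vinylpalladium intermediate (lactone formed without the aryl group), copper-free coupling at the alkynyl C–H, or slow turnover of the hindered α-silyloxy acid. The fallback separates the two bond formations. Setting out from 19 and 5, a conventional Sonogashira coupling (PdCl2(PPh3)2, CuI, Et3N, THF, rt) should give the internal alkyne (2R,3R)-2-[(tert-butyldimethylsilyl)oxy]-3-{4-[(tert-butyldimethylsilyl)oxy]phenyl}-5-[3-(3-methylbut-2-en-1-yl)-4-(triisopropylsilyloxy)phenyl]pent-4-ynoic acid F1. Carboxylate addition to the alkyne with PdCl2(MeCN)2 and Et3N in THF (5-exo-dig, then protonolysis) should then give the (3R,4S,5Z)-arylidene lactone F2, the geometric isomer of 20. Methanolysis under the conditions of step 13 removes the alkene geometry and returns to the route at 22.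

2. Step 13. What may go wrong: once the ketone is released, base may remove the C3–H (epimerisation) or trigger β-elimination of the C2 silyloxy group. Partial loss of aryl silyl groups would be harmless. The fallback avoids alkoxide altogether. Setting out from 20, trimethyltin hydroxide (Me3SnOH, 1,2-dichloroethane, 40–60 °C, then dilute HCl wash) should transfer hydroxide under near-neutral conditions to give (2R,3S)-2-[(tert-butyldimethylsilyl)oxy]-3-{4-[(tert-butyldimethylsilyl)oxy]phenyl}-5-[3-(3-methylbut-2-en-1-yl)-4-(triisopropylsilyloxy)phenyl]-4-oxopentanoic acid F3. Esterification with TMSCHN2 in MeOH–toluene at 0 °C returns to the route at 22.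

3. Step 6. What may go wrong: incomplete facial selection and slow turnover, as is typical of Z-allylic alcohols in titanium–tartrate epoxidation, which would carry the enantiomer through to the target. The fallback uses oxygen transfer from a chiral manganese salen complex to the Z-cinnamate ester (Jacobsen epoxidation), for which cis-cinnamates are favourable substrates. Setting out from 6, Sonogashira coupling with ethyl propiolate (PdCl2(PPh3)2, CuI, K2CO3, THF) should give ethyl 3-[4-(pivaloyloxy)phenyl]prop-2-ynoate F4. Lindlar semihydrogenation gives ethyl (Z)-3-[4-(pivaloyloxy)phenyl]prop-2-enoate F5. Epoxidation with (R,R)-(salen)MnCl [salen = N,N'-bis(3,5-di-tert-butylsalicylidene)cyclohexane-1,2-diamine dianion], NaOCl and 4-phenylpyridine N-oxide in CH2Cl2 at 0 °C should give ethyl (2R,3R)-3-[4-(pivaloyloxy)phenyl]oxirane-2-carboxylate F6. Reduction of the ester with NaBH4 in EtOH at 0 °C returns to the route at 10.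

**Further compounds**

F1 | step 12 | (2R,3R)-2-[(tert-butyldimethylsilyl)oxy]-3-{4-[(tert-butyldimethylsilyl)oxy]phenyl}-5-[3-(3-methylbut-2-en-1-yl)-4-(triisopropylsilyloxy)phenyl]pent-4-ynoic acid | OC(=O)[C@H](O[Si](C)(C)C(C)(C)C)[C@@H](C#Cc1ccc(O[Si](C(C)C)(C(C)C)C(C)C)c(CC=C(C)C)c1)c1ccc(O[Si](C)(C)C(C)(C)C)cc1
F2 | step 12 | (3R,4S,5Z)-3-[(tert-butyldimethylsilyl)oxy]-4-{4-[(tert-butyldimethylsilyl)oxy]phenyl}-5-{[3-(3-methylbut-2-en-1-yl)-4-(triisopropylsilyloxy)phenyl]methylidene}oxolan-2-one | O=C1O/C(=C\c2ccc(O[Si](C(C)C)(C(C)C)C(C)C)c(CC=C(C)C)c2)[C@@H](c2ccc(O[Si](C)(C)C(C)(C)C)cc2)[C@H]1O[Si](C)(C)C(C)(C)C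
F3 | step 13 | (2R,3S)-2-[(tert-butyldimethylsilyl)oxy]-3-{4-[(tert-butyldimethylsilyl)oxy]phenyl}-5-[3-(3-methylbut-2-en-1-yl)-4-(triisopropylsilyloxy)phenyl]-4-oxopentanoic acid | OC(=O)[C@H](O[Si](C)(C)C(C)(C)C)[C@@H](C(=O)Cc1ccc(O[Si](C(C)C)(C(C)C)C(C)C)c(CC=C(C)C)c1)c1ccc(O[Si](C)(C)C(C)(C)C)cc1
F4 | step 6 | ethyl 3-[4-(pivaloyloxy)phenyl]prop-2-ynoate | CCOC(=O)C#Cc1ccc(OC(=O)C(C)(C)C)cc1
F5 | step 6 | ethyl (Z)-3-[4-(pivaloyloxy)phenyl]prop-2-enoate | CCOC(=O)/C=C\c1ccc(OC(=O)C(C)(C)C)cc1
F6 | step 6 | ethyl (2R,3R)-3-[4-(pivaloyloxy)phenyl]oxirane-2-carboxylate (cis) | CCOC(=O)[C@@H]1O[C@@H]1c1ccc(OC(=O)C(C)(C)C)cc1
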